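**Assumption:** germacrane numbering is used for the ring (C6 carbinol, C7 isopropyl-bearing carbon, C8 ester carbon) and farnesane numbering for open-chain compounds; (S)-BINAP dioxide is written for step 7, its hand must be confirmed in a first run (the mirror-image catalyst gives the mirror-image ring).

## Retrosynthetic overview

1. Target 17 ⇒ aryl acetate 16 ⇒ diol 13 + acid 14 (ester C–O bond; the equatorial 8-OH is acylated, the axial allylic 6-OH stays free).
2. Diol 13 ⇒ β-hydroxy ketone 11 (C8 set by hydride delivery from the 6-OH).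
3. Ketone 11 ⇒ open-chain 9-oxofarnesal 8: one ring-forming step closes C6–C7 (farnesyl C1–C10, the bond the germacrene cyclase makes) by an enantioselective reductive aldol that also creates the isopropyl group, C6 and C7.
4. Aldehyde 8 ⇒ geranyl acetate 1 + CO + isobutenylstannane 5 (allylic oxidation, carbonylative Stille coupling).
5. Ring order: the arene is bought; the ten-membered carbocycle is the only ring made (step 7).

## Route

**Step 1**
Reactants: 1 geranyl acetate
Product: 2 (2E,6E)-8-hydroxy-3,7-dimethylocta-2,6-dien-1-yl acetate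
Conditions: SeO2 (10 mol %), t-BuOOH, salicylic acid (10 mol %), CH2Cl2, rt
Reagents that add atoms: tert-butyl hydroperoxide, CC(C)(C)OO
Why: SeO2/t-BuOOH allylic oxidation (ene reaction, then [2,3]-sigmatropic shift) attacks the more electron-rich distal alkene at its (E)-methyl group and gives the E allylic alcohol, the 2,3-alkene being deactivated by the allylic acetate.

**Step 2**
Reactants: 2 (2E,6E)-8-hydroxy-3,7-dimethylocta-2,6-dien-1-yl acetate
Product: 3 (2E,6E)-8-chloro-3,7-dimethylocta-2,6-dien-1-yl acetate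
Conditions: PPh3, hexachloroacetone, CH2Cl2, 0 °C
Reagents that add atoms: hexachloroacetone, ClC(Cl)(Cl)C(=O)C(Cl)(Cl)Cl
Why: Appel-type chlorination of a primary allylic alcohol proceeds by SN2 without allylic transposition or E/Z loss and leaves the acetate alone.

**Step 3**
Reactants: 4 (2-methylprop-1-en-1-yl)magnesium bromide
Product: 5 tributyl(2-methylprop-1-en-1-yl)stannane
Conditions: Bu3SnCl, THF, 0 °C → rt
Reagents that add atoms: tributyltin chloride, CCCC[Sn](Cl)(CCCC)CCCC
Why: Nucleophilic substitution at tin by the alkenyl Grignard reagent (transmetalation) gives the alkenylstannane; no stereo element is involved.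

**Step 4**
Reactants: 3 (2E,6E)-8-chloro-3,7-dimethylocta-2,6-dien-1-yl acetate; 5 tributyl(2-methylprop-1-en-1-yl)stannane
Product: 6 (2E,6E)-3,7,11-trimethyl-9-oxododeca-2,6,10-trien-1-yl acetate
Conditions: Pd(dba)2 (5 mol %), PPh3 (10 mol %), CO (3 atm), THF, 50 °C
Reagents that add atoms: 5 tributyl(2-methylprop-1-en-1-yl)stannane, CC(C)=C[Sn](CCCC)(CCCC)CCCC; carbon monoxide, [C-]#[O+]
Why: Carbonylative Stille coupling: the allylic chloride adds to Pd(0) with the E geometry kept, CO inserts at the primary allyl terminus and the alkenyl group is transferred from tin under neutral conditions, while the allylic acetate ionises far more slowly and does not transmetalate without added halide.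

**Step 5**
Reactants: 6 (2E,6E)-3,7,11-trimethyl-9-oxododeca-2,6,10-trien-1-yl acetate
Product: 7 (2E,6E)-9-oxofarnesol, i.e. (6E,10E)-12-hydroxy-2,6,10-trimethyldodeca-2,6,10-trien-4-one
Conditions: Novozym 435 (CAL-B), n-BuOH (5 equiv), MTBE, 30 °C
Reagents that add atoms: none
Why: Lipase-catalysed transesterification removes the primary acetate at neutral pH, so the base-sensitive β,γ-unsaturated ketone does not slip into conjugation.

**Step 6**
Reactants: 7 (2E,6E)-9-oxofarnesol
Product: 8 (2E,6E)-3,7,11-trimethyl-9-oxododeca-2,6,10-trienal (9-oxofarnesal)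
Conditions: MnO2 (20 equiv), CH2Cl2, rt
Reagents that add atoms: none
Why: MnO2 oxidation is selective for the primary allylic alcohol, is neutral and does not isomerise the 2E enal.

**Step 7**
Reactants: 8 (2E,6E)-3,7,11-trimethyl-9-oxododeca-2,6,10-trienal
Product: 11 (6S,7S)-6-hydroxygermacra-1(10)E,4E-dien-8-one, via (Z)-trichlorosilyl enolate 9 (not isolated), via trichlorosilyl aldolate 10 (not isolated)
Conditions: HSiCl3 (3 equiv), (S)-BINAP dioxide (20 mol %), CH2Cl2/EtCN, syringe-pump addition of 8 (final 0.005 M), −40 °C; then sat. aq NaHCO3, 0 °C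
Reagents that add atoms: none
Why: Proposed new method: Lewis-base-activated HSiCl3 delivers hydride through a six-membered transition state only to the s-cis β,β-dimethyl enone (the s-trans, less basic enal is spared) and so gives the (Z)-enolate 9 regiospecifically at farnesyl C10, which adds to the C1 aldehyde through a closed chair-like transition state on hexacoordinate silicon; the tether holds C5 synclinal to C8 (pseudo-axial, as in the crown conformer of the ring), so the Z-enolate gives the 6,7-cis ring (anti aldol, OH axial, iPr equatorial) and the chiral bisphosphine dioxide on silicon selects the enolate face and hence (6S,7S); the closest known chemistry is the intermolecular phosphine-oxide-catalysed HSiCl3 reductive aldol of enones with aldehydes, the Lewis-base-catalysed aldol addition of trichlorosilyl enolates, and closure of E,E-germacradienes at this same bond by intramolecular carbonyl allylation.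

**Step 8**
Reactants: 11 (6S,7S)-6-hydroxygermacra-1(10)E,4E-dien-8-one
Product: 13 (6S,7R,8S)-germacra-1(10)E,4E-diene-6,8-diol, via alkoxyborohydride 12 (not isolated)
Conditions: Me4NBH(OAc)3 (5 equiv), MeCN/AcOH, −35 °C; then aq Rochelle salt/NaHCO3
Reagents that add atoms: none
Why: Evans–Saksena reduction: the 6-OH exchanges onto boron to give 12, which delivers hydride intramolecularly to the face of the C8 carbonyl that lies on the side of O6, so the new 8-OH is trans to the 6-OH and trans to the isopropyl group; the change of descriptor at C7 (S to R) is only a change of CIP priorities.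

**Step 9**
Reactants: 13 (6S,7R,8S)-germacra-1(10)E,4E-diene-6,8-diol; 14 (E)-4-acetoxy-3-methoxycinnamic acid
Product: 16 (6S,7S,8S)-6-hydroxygermacra-1(10)E,4E-dien-8-yl (E)-3-(4-acetoxy-3-methoxyphenyl)prop-2-enoate, via O-acylisourea 15 (not isolated)
Conditions: 14 (1.05 equiv), DCC (1.1 equiv), DMAP (10 mol %), CH2Cl2, −20 → 0 °C
Reagents that add atoms: 14 (E)-4-acetoxy-3-methoxycinnamic acid, COc1cc(/C=C/C(=O)O)ccc1OC(C)=O
Why: Steglich esterification through 15: the 8-OH is equatorial and peripheral on the crown conformer, whereas the 6-OH is axial, allylic and wedged between the C4 and C10 methyl groups and the isopropyl group, so one equivalent of acid acylates O8; no stereocentre is touched.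

**Step 10**
Reactants: 16 (6S,7S,8S)-6-hydroxygermacra-1(10)E,4E-dien-8-yl (E)-3-(4-acetoxy-3-methoxyphenyl)prop-2-enoate
Product: 17 (6S,7S,8S)-6-hydroxygermacra-1(10)E,4E-dien-8-yl (E)-ferulate (CNP0378519.1)
Conditions: pyrrolidine (3 equiv), CH2Cl2, 0 °C
Reagents that add atoms: none
Why: Aminolysis of the aryl acetate (an activated ester) is much faster than attack on the conjugated secondary ferulate, and the mild conditions leave the diene and the three stereocentres untouched.

## Compound list

1 | geranyl acetate, (2E)-3,7-dimethylocta-2,6-dien-1-yl acetate | CC(=O)OC/C=C(\C)CCC=C(C)C | starting material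
2 | (2E,6E)-8-hydroxy-3,7-dimethylocta-2,6-dien-1-yl acetate | CC(=O)OC/C=C(\C)CC/C=C(\C)CO | intermediate
3 | (2E,6E)-8-chloro-3,7-dimethylocta-2,6-dien-1-yl acetate | CC(=O)OC/C=C(\C)CC/C=C(\C)CCl | intermediate
4 | (2-methylprop-1-en-1-yl)magnesium bromide (0.5 M in THF) | CC(C)=C[Mg]Br | starting material
5 | tributyl(2-methylprop-1-en-1-yl)stannane | CC(C)=C[Sn](CCCC)(CCCC)CCCC | intermediate
6 | (2E,6E)-3,7,11-trimethyl-9-oxododeca-2,6,10-trien-1-yl acetate (9-oxofarnesyl acetate) | CC(=O)OC/C=C(\C)CC/C=C(\C)CC(=O)C=C(C)C | intermediate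
7 | (2E,6E)-9-oxofarnesol, (6E,10E)-12-hydroxy-2,6,10-trimethyldodeca-2,6,10-trien-4-one | OC/C=C(\C)CC/C=C(\C)CC(=O)C=C(C)C | intermediate
8 | (2E,6E)-3,7,11-trimethyl-9-oxododeca-2,6,10-trienal (9-oxofarnesal) | O=C/C=C(\C)CC/C=C(\C)CC(=O)C=C(C)C | intermediate
9 | (2E,6E,9Z)-3,7,11-trimethyl-9-[(trichlorosilyl)oxy]dodeca-2,6,9-trienal | O=C/C=C(\C)CC/C=C(\C)C/C(O[Si](Cl)(Cl)Cl)=C/C(C)C | intermediate (not isolated)
10 | (6S,7S)-6-[(trichlorosilyl)oxy]germacra-1(10)E,4E-dien-8-one | O=C1C/C(C)=C/CC/C(C)=C/[C@H](O[Si](Cl)(Cl)Cl)[C@@H]1C(C)C | intermediate (not isolated)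
11 | (6S,7S)-6-hydroxygermacra-1(10)E,4E-dien-8-one, (3E,7E,9S,10S)-9-hydroxy-3,7-dimethyl-10-(propan-2-yl)cyclodeca-3,7-dien-1-one; OH and iPr cis | O=C1C/C(C)=C/CC/C(C)=C/[C@H](O)[C@@H]1C(C)C | intermediate
12 | tetramethylammonium diacetoxy(hydrido)borate ester of 11 at O6 | O=C1C/C(C)=C/CC/C(C)=C/[C@H](O[BH-](OC(C)=O)OC(C)=O)[C@@H]1C(C)C.C[N+](C)(C)C | intermediate (not isolated)
13 | (6S,7R,8S)-germacra-1(10)E,4E-diene-6,8-diol; 6-OH cis and 8-OH trans to iPr | O[C@H]1C/C(C)=C/CC/C(C)=C/[C@H](O)[C@@H]1C(C)C | intermediate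
14 | (E)-4-acetoxy-3-methoxycinnamic acid (4-O-acetylferulic acid) | COc1cc(/C=C/C(=O)O)ccc1OC(C)=O | starting material
15 | O-acylisourea of 14 with DCC | COc1cc(/C=C/C(=O)OC(=NC2CCCCC2)NC2CCCCC2)ccc1OC(C)=O | intermediate (not isolated)
16 | (6S,7S,8S)-6-hydroxygermacra-1(10)E,4E-dien-8-yl (E)-3-(4-acetoxy-3-methoxyphenyl)prop-2-enoate | COc1cc(/C=C/C(=O)O[C@H]2C/C(C)=C/CC/C(C)=C/[C@H](O)[C@@H]2C(C)C)ccc1OC(C)=O | intermediate
17 | (6S,7S,8S)-6-hydroxygermacra-1(10)E,4E-dien-8-yl (E)-ferulate | COc1cc(/C=C/C(=O)O[C@H]2C/C(C)=C/CC/C(C)=C/[C@H](O)[C@@H]2C(C)C)ccc1O | target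

## Step count and risks

Total steps: 10. Longest linear sequence: 9 (steps 1, 2, 4–10 from geranyl acetate; step 3 is a one-step side branch).

**Step 7 (macrocyclic reductive aldol).** It can fail by reduction of the enal, oligomerisation, or poor diastereo- or enantiocontrol. The fallback sets out from 6 and comes back at 11, separating enolate formation from ring closure. Rh-catalysed 1,4-hydrosilylation of 6 (Et3SiH, RhCl(PPh3)3), run before any aldehyde is present, gives (2E,6E,9Z)-3,7,11-trimethyl-9-[(triethylsilyl)oxy]dodeca-2,6,9-trien-1-yl acetate F1. Lipase transesterification gives the alcohol (2E,6E,9Z)-3,7,11-trimethyl-9-[(triethylsilyl)oxy]dodeca-2,6,9-trien-1-ol F2, and MnO2 gives the enal (2E,6E,9Z)-3,7,11-trimethyl-9-[(triethylsilyl)oxy]dodeca-2,6,9-trienal F3. F3 is then closed by an intramolecular Mukaiyama aldol addition under high dilution with SiCl4 and a chiral bisphosphoramide Lewis base, and bicarbonate work-up gives 11.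

**Step 8 (directed reduction in acetic acid).** The E,E-germacradiene may undergo acid-induced transannular cyclisation. The fallback sets out from 11 and comes back at 13 under neutral conditions. An Evans–Tishchenko reduction (acetaldehyde, 20 mol % SmI2, THF, −10 °C) sets C8 by intramolecular hydride transfer from the O6 hemiacetal and gives (6S,7R,8S)-8-hydroxygermacra-1(10)E,4E-dien-6-yl acetate F4. Methanolysis of F4 (K2CO3, MeOH, 0 °C) gives 13.

**Step 9 (regioselective mono-acylation).** The 6-ester or the diester may form. The fallback sets out from 13 and comes back at 16 without any competition between the two hydroxyls. MnO2 oxidises only the allylic 6-OH and gives (7R,8S)-8-hydroxygermacra-1(10)E,4E-dien-6-one F5. An Evans–Tishchenko reaction of F5 with commercial (E)-4-acetoxy-3-methoxycinnamaldehyde (SmI2 cat., THF, −10 °C) places the acyl group on O8 and returns hydride to C6 from the O8 side, which restores the 6-OH trans to O8 and cis to the isopropyl group, giving 16.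

## Further compounds

F1 | step 7 | (2E,6E,9Z)-3,7,11-trimethyl-9-[(triethylsilyl)oxy]dodeca-2,6,9-trien-1-yl acetate | CC(=O)OC/C=C(\C)CC/C=C(\C)C/C(O[Si](CC)(CC)CC)=C/C(C)C
F2 | step 7 | (2E,6E,9Z)-3,7,11-trimethyl-9-[(triethylsilyl)oxy]dodeca-2,6,9-trien-1-ol | OC/C=C(\C)CC/C=C(\C)C/C(O[Si](CC)(CC)CC)=C/C(C)C
F3 | step 7 | (2E,6E,9Z)-3,7,11-trimethyl-9-[(triethylsilyl)oxy]dodeca-2,6,9-trienal | O=C/C=C(\C)CC/C=C(\C)C/C(O[Si](CC)(CC)CC)=C/C(C)C
F4 | step 8 | (6S,7R,8S)-8-hydroxygermacra-1(10)E,4E-dien-6-yl acetate | O[C@H]1C/C(C)=C/CC/C(C)=C/[C@H](OC(C)=O)[C@@H]1C(C)C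
F5 | step 9 | (7R,8S)-8-hydroxygermacra-1(10)E,4E-dien-6-one | O[C@H]1C/C(C)=C/CC/C(C)=C/C(=O)[C@@H]1C(C)C
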